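**Retrosynthetic overview**
1. Target 23 ← O-acetylation ← hydroxyquinone 22 ← Fremy oxidation of resorcinol 21; ring C is carried through the route as a symmetric 4-isopropyl-3,5-dimethoxyphenyl group.
2. Ring B (formed last): C7–C8 bond by intramolecular Friedel–Crafts alkylation of an allyl cation built on the C5 ketone; a Δ5→Δ6 alkene shift then sets C5.
3. Lactone ring (second): C10–C20 by reversible formaldehyde aldol, locked by lactonisation onto the C19 ester, which sets C10 relative to C4; C9–C10 by Pd α-arylation.
4. Ring A (first, key step): enantioselective one-carbon ring expansion of cyclopentanone with methyl 2-diazopropanoate gives the (S) α-quaternary β-keto ester (C4).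
5. Ring order: A (ring expansion) → lactone bridge → B → oxidation of the arene to the quinone (C).

Assumption: abietane numbering is used for the tricycles; "19,20-olide" means C19 is the lactone carbonyl and its oxygen is bonded to C20; the target SMILES corresponds to (4S,5R,10R).

**Route**

Step 1
Reactants: 1 resorcinol
Product: 2 1,3-dimethoxybenzene
Conditions: MeI, K2CO3, DMF, 25 °C
Reagents that add atoms: iodomethane, CI
Why: Williamson O-methylation of both phenols gives the ether needed for directed lithiation; no stereocentre.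

Step 2
Reactants: 2 1,3-dimethoxybenzene; 3 acetone
Product: 6 1,3-dimethoxy-2-(propan-2-yl)benzene, via (2,6-dimethoxyphenyl)lithium 4 (not isolated), via 2-(2,6-dimethoxyphenyl)propan-2-ol 5 (not isolated)
Conditions: n-BuLi, THF, 0 → 25 °C; acetone, −78 → 0 °C; then Et3SiH, TFA, CH2Cl2, 0 → 25 °C
Reagents that add atoms: none
Why: Directed ortho-metalation between the two methoxy groups, 1,2-addition to acetone and ionic hydrogenation of the doubly ortho-stabilised tertiary benzylic cation give the isopropyl arene; no stereocentre.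

Step 3
Reactants: 6 1,3-dimethoxy-2-(propan-2-yl)benzene
Product: 8 5-bromo-1,3-dimethoxy-2-(propan-2-yl)benzene, via aryl pinacol boronate 7 (not isolated)
Conditions: [Ir(OMe)(cod)]2 (1.5 mol %), dtbpy, B2pin2, THF, 80 °C; then CuBr2, MeOH/H2O, 80 °C
Reagents that add atoms: copper(II) bromide, [Cu+2].[Br-].[Br-]; bis(pinacolato)diboron, CC1(C)OB(OC1(C)C)B1OC(C)(C)C(C)(C)O1 (its atoms stay only in 7)
Why: Sterically controlled Ir-catalysed C–H borylation (Hartwig–Miyaura) takes the only C–H not flanked by a substituent, and Cu(II) bromodeboronation gives the bromide in one pot; no stereocentre.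

Step 4
Reactants: 9 methyl L-alaninate hydrochloride
Product: 10 methyl 2-diazopropanoate
Conditions: isoamyl nitrite, NaOAc, AcOH (cat.), CHCl3, reflux
Reagents that add atoms: isoamyl nitrite, CC(C)CCON=O
Why: Diazotisation of the α-amino ester with an alkyl nitrite gives the ester-stabilised diazo compound; the alanine stereocentre is deliberately destroyed.

Step 5
Reactants: 11 cyclopentanone; 10 methyl 2-diazopropanoate
Product: 12 methyl (1S)-1-methyl-2-oxocyclohexane-1-carboxylate
Conditions: Sc(OTf)3 (10 mol %), chiral N,N′-dioxide ligand (11 mol %, antipode chosen for S), 4 Å MS, CH2Cl2, −20 °C, slow addition of 10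
Reagents that add atoms: none
Why: Proposed new method: the chiral Sc(III) complex binds the ketone so that one prochiral face of the diazo carbon adds to C=O, and the ring C–C bond antiperiplanar to N2 then migrates stereospecifically with loss of N2 (Tiffeneau–Demjanov-type 1,2-shift), turning the five-membered ring into ring A and fixing C4 as S; the closest known reaction type is chiral Lewis acid-catalysed homologation of cyclohexanones and activated ketones with bulky α-alkyl-α-diazo esters, not yet shown for the 5→6 expansion of unactivated cyclopentanone with a small methyl diazopropanoate.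

Step 6
Reactants: 12 methyl (1S)-1-methyl-2-oxocyclohexane-1-carboxylate; 8 5-bromo-1,3-dimethoxy-2-(propan-2-yl)benzene
Product: 13 methyl (1S)-3-[3,5-dimethoxy-4-(propan-2-yl)phenyl]-1-methyl-2-oxocyclohexane-1-carboxylate (C3 epimers)
Conditions: Pd2(dba)3 (1 mol %), XPhos, K3PO4, toluene, 90 °C
Reagents that add atoms: none
Why: Buchwald–Hartwig-type Pd-catalysed ketone α-arylation at the only enolisable position (C10) forms the C9–C10 bond; C10 is an inconsequential epimer mixture and C4 has no α-H to scramble.

Step 7
Reactants: 13 methyl (1S)-3-[3,5-dimethoxy-4-(propan-2-yl)phenyl]-1-methyl-2-oxocyclohexane-1-carboxylate; 14 formaldehyde (as paraformaldehyde)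
Product: 16 (1S,5R)-5-[3,5-dimethoxy-4-(propan-2-yl)phenyl]-1-methyl-3-oxabicyclo[3.3.1]nonane-2,9-dione, via cis-hydroxymethyl keto ester 15 (not isolated)
Conditions: (CH2O)n, Cs2CO3 (0.3 equiv), 5 Å MS, DMF, 40 °C
Reagents that add atoms: none
Why: The crossed aldol (hydroxymethylation) of the α-aryl enolate is reversible and only the epimer with CH2OH cis (1,3-diaxial) to the ester can lactonise, so retro-aldol/aldol funnels the material into the bridged lactone and sets C10 (R) relative to C4.

Step 8
Reactants: 16 (1S,5R)-5-[3,5-dimethoxy-4-(propan-2-yl)phenyl]-1-methyl-3-oxabicyclo[3.3.1]nonane-2,9-dione; 17 vinylmagnesium bromide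
Product: 19 (4S,10S)-12,14-dimethoxyabieta-5,8,11,13-tetraen-19,20-olide, via tertiary allylic alcohol 18 (not isolated)
Conditions: CeCl3, THF, −78 °C; then MsOH, CH2Cl2, −78 → 0 °C
Reagents that add atoms: none
Why: Organocerium 1,2-addition to the hindered non-enolisable ketone, then acid ionisation to an allyl cation and intramolecular Friedel–Crafts alkylation (SN1′) at the ortho carbon activated by both methoxy groups closes ring B; the C5 carbinol centre is erased, so its configuration does not matter.

Step 9
Reactants: 19 (4S,10S)-12,14-dimethoxyabieta-5,8,11,13-tetraen-19,20-olide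
Product: 20 (4S,5R,10R)-12,14-dimethoxyabieta-6,8,11,13-tetraen-19,20-olide
Conditions: KOtBu (0.3 equiv), DMSO, 25 °C
Reagents that add atoms: none
Why: Base-catalysed prototropic alkene isomerisation through the benzylic/allylic carbanion moves the alkene into conjugation with the arene, and reversible protonation at C5 is expected to give the thermodynamically favoured trans A/B fusion (C6 on the less hindered lactone side, H-5 anti to C20), setting C5 (R).

Step 10
Reactants: 20 (4S,5R,10R)-12,14-dimethoxyabieta-6,8,11,13-tetraen-19,20-olide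
Product: 21 (4S,5R,10R)-12,14-dihydroxyabieta-6,8,11,13-tetraen-19,20-olide
Conditions: BBr3, CH2Cl2, −78 → 0 °C; then H2O
Reagents that add atoms: none
Why: Lewis acid-mediated SN2 demethylation of both aryl methyl ethers proceeds at low temperature without touching the neopentyl lactone; stereocentres are unaffected.

Step 11
Reactants: 21 (4S,5R,10R)-12,14-dihydroxyabieta-6,8,11,13-tetraen-19,20-olide
Product: 22 (4S,5R,10R)-12-hydroxy-11,14-dioxoabieta-6,8,12-trien-19,20-olide
Conditions: (KSO3)2NO, KH2PO4, acetone/H2O, 0 → 25 °C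
Reagents that add atoms: Fremy's salt (potassium nitrosodisulfonate), [K+].[K+].[O]N(S([O-])(=O)=O)S([O-])(=O)=O
Why: Teuber oxidation attacks the only free ring position (C11, para to the C14 phenol) and gives the 2-hydroxy-1,4-benzoquinone, the same tautomer whichever phenol reacts; stereocentres are unaffected.

Step 12
Reactants: 22 (4S,5R,10R)-12-hydroxy-11,14-dioxoabieta-6,8,12-trien-19,20-olide
Product: 23 (4S,5R,10R)-12-acetoxy-11,14-dioxoabieta-6,8,12-trien-19,20-olide (CNP0596241.1)
Conditions: Ac2O, pyridine, DMAP (cat.), CH2Cl2, 0 °C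
Reagents that add atoms: acetic anhydride, CC(=O)OC(C)=O
Why: O-acylation of the acidic quinone hydroxyl (a vinylogous acid) gives the acetate; stereocentres are unaffected.

**Compound list**
1 | resorcinol | Oc1cccc(O)c1 | starting material
2 | 1,3-dimethoxybenzene | COc1cccc(OC)c1 | intermediate
3 | acetone | CC(C)=O | starting material
4 | (2,6-dimethoxyphenyl)lithium | [Li]c1c(OC)cccc1OC | intermediate
5 | 2-(2,6-dimethoxyphenyl)propan-2-ol | COc1cccc(OC)c1C(C)(C)O | intermediate
6 | 1,3-dimethoxy-2-(propan-2-yl)benzene | COc1cccc(OC)c1C(C)C | intermediate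
7 | 2-[3,5-dimethoxy-4-(propan-2-yl)phenyl]-4,4,5,5-tetramethyl-1,3,2-dioxaborolane | COc1cc(cc(OC)c1C(C)C)B2OC(C)(C)C(C)(C)O2 | intermediate
8 | 5-bromo-1,3-dimethoxy-2-(propan-2-yl)benzene | COc1cc(Br)cc(OC)c1C(C)C | intermediate
9 | methyl L-alaninate hydrochloride | C[C@H](N)C(=O)OC.Cl | starting material
10 | methyl 2-diazopropanoate | COC(=O)C(C)=[N+]=[N-] | intermediate
11 | cyclopentanone | O=C1CCCC1 | starting material
12 | methyl (1S)-1-methyl-2-oxocyclohexane-1-carboxylate | COC(=O)[C@@]1(C)CCCCC1=O | intermediate
13 | methyl (1S)-3-[3,5-dimethoxy-4-(propan-2-yl)phenyl]-1-methyl-2-oxocyclohexane-1-carboxylate (C3 epimers) | COC(=O)[C@@]1(C)CCCC(c2cc(OC)c(C(C)C)c(OC)c2)C1=O | intermediate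
14 | formaldehyde | C=O | starting material
15 | methyl (1S,3R)-3-[3,5-dimethoxy-4-(propan-2-yl)phenyl]-3-(hydroxymethyl)-1-methyl-2-oxocyclohexane-1-carboxylate | COc1cc(cc(OC)c1C(C)C)[C@@]2(CO)CCC[C@](C)(C(=O)OC)C2=O | intermediate
16 | (1S,5R)-5-[3,5-dimethoxy-4-(propan-2-yl)phenyl]-1-methyl-3-oxabicyclo[3.3.1]nonane-2,9-dione | COc1cc(cc(OC)c1C(C)C)[C@]23CCC[C@](C)(C(=O)OC2)C3=O | intermediate
17 | vinylmagnesium bromide | C=C[Mg]Br | starting material
18 | (1S,5R)-5-[3,5-dimethoxy-4-(propan-2-yl)phenyl]-9-ethenyl-9-hydroxy-1-methyl-3-oxabicyclo[3.3.1]nonan-2-one (C9 epimers) | COc1cc(cc(OC)c1C(C)C)[C@]23CCC[C@](C)(C(=O)OC2)C3(O)C=C | intermediate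
19 | (4S,10S)-12,14-dimethoxyabieta-5,8,11,13-tetraen-19,20-olide | COc1cc2c(c(OC)c1C(C)C)CC=C1[C@@](C)(C(=O)OC3)CCC[C@]213 | intermediate
20 | (4S,5R,10R)-12,14-dimethoxyabieta-6,8,11,13-tetraen-19,20-olide | COc1cc2c(c(OC)c1C(C)C)C=C[C@H]1[C@@](C)(C(=O)OC3)CCC[C@]213 | intermediate
21 | (4S,5R,10R)-12,14-dihydroxyabieta-6,8,11,13-tetraen-19,20-olide | Oc1cc2c(c(O)c1C(C)C)C=C[C@H]1[C@@](C)(C(=O)OC3)CCC[C@]213 | intermediate
22 | (4S,5R,10R)-12-hydroxy-11,14-dioxoabieta-6,8,12-trien-19,20-olide | OC1=C(C(C)C)C(=O)C2=C(C1=O)[C@]13CCC[C@](C)(C(=O)OC1)[C@@H]3C=C2 | intermediate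
23 | (4S,5R,10R)-12-acetoxy-11,14-dioxoabieta-6,8,12-trien-19,20-olide (CNP0596241.1) | CC(=O)OC1=C(C(C)C)C(=O)C2=C(C1=O)[C@]13CCC[C@](C)(C(=O)OC1)[C@@H]3C=C2 | target

**Totals**
Total steps: 12. Longest linear sequence: 10 (steps 1, 2, 3, 6–12, from resorcinol); the ring-A branch (steps 4, 5) joins at step 6.

**Three steps most likely to fail**

Step 5 (proposed new enantioselective ring expansion). The risk is low ee or epoxide/C–H insertion by-products with a small methyl diazo ester. The fallback sets out from 11: BF3·OEt2-promoted homologation of cyclopentanone with methyl diazoacetate (a known Tiffeneau–Demjanov-type diazoacetate ring expansion) gives methyl 2-oxocyclohexane-1-carboxylate F1. F1 is then C-methylated with MeI under chiral phase-transfer catalysis (quaternary ammonium salt, Cs2CO3, toluene), a known asymmetric β-keto ester alkylation, and the route is rejoined at 12. The ring is still built by ring expansion, but C4 is set by enolate alkylation.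

Step 8 (vinyl addition and cationic ring-B closure in one pot). The risks are attack on the lactone, retro-aldol fragmentation of the alkoxide, and poor ionisation next to the lactone carbonyl. The fallback sets out from 16: ethynylmagnesium bromide/CeCl3 gives the propargylic alcohol (1S,5R)-5-[3,5-dimethoxy-4-(propan-2-yl)phenyl]-9-ethynyl-9-hydroxy-1-methyl-3-oxabicyclo[3.3.1]nonan-2-one F2. PtCl2-catalysed 6-endo-dig hydroarylation of the electron-rich arene then closes ring B without a cation at C5, giving (4S,10R)-5-hydroxy-12,14-dimethoxyabieta-6,8,11,13-tetraen-19,20-olide F3. Ionic deoxygenation (Et3SiH, BF3·OEt2) delivers hydride to the unhindered benzylic terminus of the allyl cation, and the route is rejoined at 19.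

Step 9 (alkene isomerisation and C5 configuration). The risks are lactone opening by alkoxide in DMSO and an unfavourable cis/trans ratio at C5, since the thermodynamic preference for the trans fusion is argued from sterics, not proven. The fallback sets out from 19 and postpones the isomerisation to the quinone level, where C7–H and C5–H are vinylogously acidic and very mild base suffices. BBr3 gives (4S,10S)-12,14-dihydroxyabieta-5,8,11,13-tetraen-19,20-olide F4, and Fremy's salt gives (4S,10R)-12-hydroxy-11,14-dioxoabieta-5,8,12-trien-19,20-olide F5. Et3N in CH2Cl2 then moves the alkene into conjugation by vinylogous enolisation and reprotonation at C5 under equilibrium control, and the route is rejoined at 22.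

**Further compounds**
F1 | step 5 | methyl 2-oxocyclohexane-1-carboxylate | COC(=O)C1CCCCC1=O
F2 | step 8 | (1S,5R)-5-[3,5-dimethoxy-4-(propan-2-yl)phenyl]-9-ethynyl-9-hydroxy-1-methyl-3-oxabicyclo[3.3.1]nonan-2-one (C9 epimers) | COc1cc(cc(OC)c1C(C)C)[C@]23CCC[C@](C)(C(=O)OC2)C3(O)C#C
F3 | step 8 | (4S,10R)-5-hydroxy-12,14-dimethoxyabieta-6,8,11,13-tetraen-19,20-olide (C5 epimers) | COc1cc2c(c(OC)c1C(C)C)C=CC1(O)[C@@](C)(C(=O)OC3)CCC[C@]213
F4 | step 9 | (4S,10S)-12,14-dihydroxyabieta-5,8,11,13-tetraen-19,20-olide | Oc1cc2c(c(O)c1C(C)C)CC=C1[C@@](C)(C(=O)OC3)CCC[C@]213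
F5 | step 9 | (4S,10R)-12-hydroxy-11,14-dioxoabieta-5,8,12-trien-19,20-olide | OC1=C(C(C)C)C(=O)C2=C(C1=O)[C@]13CCC[C@](C)(C(=O)OC1)C3=CC2
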